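Time was my first question, because these recipes differ in when things go in, so I asked how long starting material stays in a flask.

| flask | starting material | reagent | second substrate | protic impurity | remark | time |
|---|---|---|---|---|---|---|
| west | 0.0020 M | 2.4 mM | 2 mM | 0.040 mM | run made earlier |  |
| south-west | 0.0010 M | 2.4 mM | 2 mM | 0.040 mM | run made earlier |  |
| south | 0.0040 M | 2.4 mM | 2 mM | 0.040 mM | run made earlier |  |
| Friday's | 0.0020 M | 2.40 mM (fed, over 2.0 min) | 2.00 mM | 0.0400 mM | all else is in the flask from the start; the feed brings no volume worth counting | 3.0 min |
| Tuesday's | 0.0020 M (in portions, 3, over 2.0 min) | 2.40 mM | 2.00 mM | 0.0400 mM | first portion at the start, last at 2.0 min | 3.0 min |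
| Monday's | 0.0020 M (fed, over 12 s) | 2.40 mM | 2.00 mM | 0.0400 mM | all else is in the flask from the start; the feed brings no volume worth counting | 3.0 min |
| Saturday's | 0.0020 M (fed, over 2.0 min) | 2.40 mM | 2.00 mM | 0.0400 mM | all else is in the flask from the start; the feed brings no volume worth counting | 3.0 min |
| Thursday's | 0.0020 M | 2.40 mM | 2.00 mM | 0.0400 mM | everything together at the start | 3.0 min |

| run | time / min | target / % | starting material / % |
|---|---|---|---|
| west | 0.250 | 25.7 | 18.3 |
| west | 0.333 | 27.3 | 12.9 |
| west | 0.500 | 30.2 | 8.1 |
| west | 0.833 | 33.0 | 3.7 |
| west | 1.33 | 35.8 | 1.7 |
| west | 2.00 | 36.5 | 1.2 |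
| west | 3.00 | 37.4 | 0 |
| south-west | 0.333 | 26.3 | 8.6 |
| south-west | 0.667 | 28.1 | 3.0 |
| south-west | 1.00 | 28.8 | 0.4 |
| south-west | 1.33 | 29.4 | 0 |
| south-west | 1.50 | 28.8 | 1.4 |
| south-west | 2.00 | 29.0 | 0.5 |
| south-west | 2.50 | 30.6 | 1.4 |
| south | 0.333 | 30.0 | 25.5 |
| south | 0.667 | 37.0 | 15.2 |
| south | 1.00 | 39.9 | 13.3 |
| south | 1.33 | 41.7 | 10.4 |
| south | 1.50 | 43.3 | 10.1 |
| south | 2.00 | 44.6 | 8.3 |
| south | 2.50 | 46.1 | 7.3 |

(scatter of a reading: 0.5 percentage points)



- the best flask by amount of target, in percent of the starting material charged; "all alike" if 1.5 percentage points covers them all (Friday's / Tuesday's / Monday's / Saturday's / Thursday's / all alike)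
- amount of target at the end, in percent of the starting material charged, Friday's
- amount of target at the end, in percent of the starting material charged, Tuesday's
- amount of target at the end, in percent of the starting material charged, Monday's
- amount of target at the end, in percent of the starting material charged, Saturday's
- amount of target at the end, in percent of the starting material charged, Thursday's

The west run has Thursday's charges, and its starting material was down to 1.7% at 1.33 min. I called the time in which nearly all of a charge of starting material leaves the flask its life, and read it there as 1.33 min.

Friday's flask feeds the reagent over 2.0 min, and I looked at two extremes. With the whole reagent present from the start it is the west run, which gave 37.4% of target at 3.00 min. With the reagent arriving after the life, I counted the target as zero. I expected the real flask to lie between them, and I took the target to follow the reagent standing during the life. The amount fed by a steady feed rises in a straight line, so its mean over the life is 33.3% of the charge; I counted all of it as standing, and that share of the west figure is 12.4%. In replacing the curve by its mean I expected errors both ways: starting material falls while the fed reagent rises, which pulls the figure down, and with less reagent I expected starting material to last longer, which pulls it up. I kept the figure as rough.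

The life also gave me a test for rest: the last addition plus one life should lie before the end. For Tuesday's that sum is 3.33 min, later than the 3.0 min allowed, so I expected Tuesday's to be unfinished.

The forecast gave 23% for Friday's, against my 12.4%, then 37% for Tuesday's, 37.2% for Monday's, 36.5% for Saturday's and 37.3% for Thursday's, and it named Thursday's as best. Its ground was this: “Both routes are first order in starting material, so selectivity depends only on the remaining reagent and second substrate, not on how the starting material is dosed.”

Monday's came out best at 42.0%, with Tuesday's and Saturday's at 38.9%, Thursday's at 37.5% and Friday's at 12.7%, which is 34.0% of the west figure against my share of 33.3%.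

    starting material + reagent → target (k = 23.0 M⁻¹ s⁻¹)
    starting material ⇌ dormant form (K = 0.320, k = 0.00490 s⁻¹)
    starting material + protic impurity → quenched substrate (k = 2300 M⁻¹ s⁻¹)
    starting material + second substrate → cross product (k = 80.0 M⁻¹ s⁻¹)
    second substrate + reagent → second product (k = 21.0 M⁻¹ s⁻¹)

Friday's had 0.358% of starting material left at the end, and ten times the time took its target from 12.7% to 13.9%. Monday's held 1.71% of starting material at the end, and the same wait took its target from 42.0% to 44.9%. Tuesday's still held 21.7% of starting material at the end, and its target went from 38.9% to 51.1% at 30.0 min.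

The runs stem from a simulated flask on assumed constants, noise included.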